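## Retrosynthetic overview

1. Target ⇐ its dimethyl ester: the C-8 methylene comes from a C-8 ketone (Zn/CH2Br2/TiCl4), and the C-13=C-14 enoate from cross-metathesis of an isopropenyl side chain with methyl acrylate.
2. The C-4 quaternary centre (late methylation of the ester enolate) and H-9 (kinetic protonation) are both set on a cis-fused bicyclic C-8/C-9 silyl enol ether.
3. Key step: the C-1–C-10 bond is formed by 6-exo cyclisation of a primary alkyl radical onto a tetrasubstituted cyclohexenone. Ring B is present from the start and ring A is closed second; the step sets quaternary C-10 and the cis ring fusion, and the resulting enolate is trapped.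
4. The cyclisation precursor comes from a 4-substituted 3-methylcyclohexenone: allylic oxidation, α-iodination and B-alkyl Suzuki coupling (isoprene) for the C-9 chain, and (R)-epichlorohydrin for C-1 to C-3 with C-2 preset.
5. The C-4–C-5 bond and the C-5 configuration come from a Johnson–Claisen rearrangement of (R)-2-methylcyclohex-2-en-1-ol (CBS reduction).

Assumption: bicyclic compounds carry labdane-type locants (C-1 to C-10 ring carbons, C-11 to C-16 side chain, C-17 exocyclic methylene carbon, C-18 methyl and C-19 carboxyl carbon on C-4, C-20 methyl on C-10); with these labels the target SMILES is (2S,4R,5S,9R,10R,13E) with a cis-fused decalin (H-5, H-9, 2-OH, 4-CH3 and 10-CH3 all on one face).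

## Route

Step 1
Reactants: 1 2-methylcyclohex-2-en-1-one
Product: 2 (R)-2-methylcyclohex-2-en-1-ol
Conditions: (S)-2-methyl-CBS-oxazaborolidine (10 mol %), BH3·SMe2, THF, −20 °C
Reagents that add atoms: none
Why: Corey–Bakshi–Shibata reduction delivers hydride to one carbonyl face with the 2-methylvinyl arm acting as the large group, giving the (R)-allylic alcohol whose configuration is later relayed to C-5.

Step 2
Reactants: 2 (R)-2-methylcyclohex-2-en-1-ol; 3 trimethyl orthoacetate
Product: 4 methyl 2-[(1R)-2-methylcyclohex-2-en-1-yl]acetate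
Conditions: MeC(OMe)3 (5 equiv), EtCO2H (cat.), 135 °C, MeOH distilled off
Reagents that add atoms: none
Why: Johnson–Claisen rearrangement of the mixed ketene acetal is a suprafacial [3,3] shift across the ring, so the new C-4–C-5 bond forms on the face that carried the oxygen (C-5 set) and the alkene moves to C-9/C-10.

Step 3
Reactants: 4 methyl 2-[(1R)-2-methylcyclohex-2-en-1-yl]acetate; 5 (R)-epichlorohydrin
Product: 7 methyl 2-[(1R)-2-methylcyclohex-2-en-1-yl]-3-[(2R)-oxiran-2-yl]propanoate (epimers at the ester α-carbon), via chlorohydrin ester 6 (not isolated)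
Conditions: LiN(iPr)2, THF, −78 °C; Et2AlCl; 5, −78 → −20 °C; H2O work-up; then K2CO3, MeOH, rt
Reagents that add atoms: none
Why: Ester-enolate alkylation with an epoxide: the diethylaluminium enolate opens 5 at its ring CH2 (SN2, the C–O bond at the stereocentre is untouched) and K2CO3 closes the chlorohydrin to the (R)-epoxide, so C-2 comes from the chiral pool, while the new centre next to the ester forms as a mixture that is erased by enolisation in step 9.

Step 4
Reactants: 7 methyl 2-[(1R)-2-methylcyclohex-2-en-1-yl]-3-[(2R)-oxiran-2-yl]propanoate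
Product: 8 methyl 2-[(1R)-2-methyl-4-oxocyclohex-2-en-1-yl]-3-[(2R)-oxiran-2-yl]propanoate
Conditions: CrO3, 3,5-dimethylpyrazole, CH2Cl2, −20 °C
Reagents that add atoms: chromium trioxide, O=[Cr](=O)=O
Why: Allylic C–H oxidation with the CrO3–3,5-dimethylpyrazole complex takes the unhindered ring CH2 next to the CH= carbon (as 1-methylcyclohexene gives 3-methylcyclohex-2-enone) and leaves epoxide, ester and C-5 untouched.

Step 5
Reactants: 8 methyl 2-[(1R)-2-methyl-4-oxocyclohex-2-en-1-yl]-3-[(2R)-oxiran-2-yl]propanoate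
Product: 9 methyl 2-[(1R)-3-iodo-2-methyl-4-oxocyclohex-2-en-1-yl]-3-[(2R)-oxiran-2-yl]propanoate
Conditions: I2, K2CO3, DMAP (cat.), THF/H2O, rt
Reagents that add atoms: iodine, II
Why: α-Iodination of the enone (conjugate addition of DMAP, iodination of the enolate, elimination; Baylis–Hillman-type mechanism) places iodine on C-9, and the basic medium keeps the epoxide closed.

Step 6
Reactants: 9 methyl 2-[(1R)-3-iodo-2-methyl-4-oxocyclohex-2-en-1-yl]-3-[(2R)-oxiran-2-yl]propanoate; 10 isoprene
Product: 12 methyl 2-[(1R)-2-methyl-3-(3-methylbut-3-en-1-yl)-4-oxocyclohex-2-en-1-yl]-3-[(2R)-oxiran-2-yl]propanoate, via alkylborane 11 (not isolated)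
Conditions: 10, 9-BBN-H, THF, 0 °C → rt; then 9, PdCl2(dppf) (5 mol %), AsPh3, Cs2CO3, DMF/H2O, rt
Reagents that add atoms: none
Why: Hydroboration of the monosubstituted alkene of isoprene followed by B-alkyl Suzuki–Miyaura coupling with the α-iodoenone joins C-9 to C-11 under mild aqueous base that spares epoxide and ester.

Step 7
Reactants: 12 methyl 2-[(1R)-2-methyl-3-(3-methylbut-3-en-1-yl)-4-oxocyclohex-2-en-1-yl]-3-[(2R)-oxiran-2-yl]propanoate
Product: 14 methyl (4R)-5-iodo-2-[(1R)-2-methyl-3-(3-methylbut-3-en-1-yl)-4-oxocyclohex-2-en-1-yl]-4-(triethylsilyloxy)pentanoate, via iodohydrin 13 (not isolated)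
Conditions: LiI, AcOH, THF, rt; then Et3SiOTf, 2,6-lutidine, CH2Cl2, −78 °C
Reagents that add atoms: lithium iodide, [Li+].[I-]; triethylsilyl triflate, CC[Si](CC)(CC)OS(=O)(=O)C(F)(F)F
Why: Acid-buffered iodide opening of the terminal epoxide at its CH2 carbon (SN2) gives the primary iodide without touching C-2, and silylation masks the alcohol so that it cannot quench the enolate formed in step 8.

Step 8
Reactants: 14 methyl (4R)-5-iodo-2-[(1R)-2-methyl-3-(3-methylbut-3-en-1-yl)-4-oxocyclohex-2-en-1-yl]-4-(triethylsilyloxy)pentanoate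
Product: 16 methyl (2R,5R,10S)-10-methyl-9-(3-methylbut-3-en-1-yl)-2-(triethylsilyloxy)-8-(trimethylsilyloxy)-cis-decal-8-ene-4-carboxylate (C-4 epimers), via diiodosamarium enolate 15 (not isolated)
Conditions: SmI2 (2.5 equiv, added slowly), HMPA, THF, −78 → −20 °C; then Me3SiCl, Et3N, −78 °C → rt
Reagents that add atoms: chlorotrimethylsilane, C[Si](C)(C)Cl
Why: Samarium diiodide-mediated radical cyclisation with radical–polar crossover: electron transfer to the C–I bond gives the primary C-1 radical, which adds 6-exo to the enone β-carbon C-10 through a chair transition state in which the C-5 tether is pseudoaxial (allylic 1,2-strain against the C-10 methyl) and the silyloxy group equatorial, so the quaternary centre forms with cis ring fusion, and a second electron turns the α-keto radical into the tetrasubstituted samarium enolate that Me3SiCl traps on oxygen.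

Step 9
Reactants: 16 methyl (2R,5R,10S)-10-methyl-9-(3-methylbut-3-en-1-yl)-2-(triethylsilyloxy)-8-(trimethylsilyloxy)-cis-decal-8-ene-4-carboxylate (C-4 epimers)
Product: 18 methyl (2S,4R,5S,9S,10S)-2-hydroxy-4,10-dimethyl-9-(3-methylbut-3-en-1-yl)-8-oxo-cis-decalin-4-carboxylate, via methylated bis-silyl ether 17 (not isolated)
Conditions: LiN(iPr)2, THF/HMPA, −78 → −30 °C; MeI; then n-Bu4NF, AcOH, THF, −78 °C → rt
Reagents that add atoms: iodomethane, CI
Why: Ester-enolate alkylation then kinetic protonation: in the favoured chair–chair form (2-silyloxy and 10-CH3 equatorial on ring A, C-10–C-9 bond axial) the α-face of C-4 is shielded by the syn-axial C-9, so MeI enters equatorially from the β-face (C-4 set, ester axial), and fluoride cleavage of the silyl enol ether with AcOH as proton source protonates C-9 from the same open β-face (its α-face is screened by C-4 and the axial ester), placing H-9 cis to the angular methyl.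

Step 10
Reactants: 18 methyl (2S,4R,5S,9S,10S)-2-hydroxy-4,10-dimethyl-9-(3-methylbut-3-en-1-yl)-8-oxo-cis-decalin-4-carboxylate; 19 methyl acrylate
Product: 20 methyl (2S,4R,5S,9S,10S)-2-hydroxy-9-[(3E)-5-methoxy-3-methyl-5-oxopent-3-en-1-yl]-4,10-dimethyl-8-oxo-cis-decalin-4-carboxylate
Conditions: 19 (10 equiv), second-generation Grubbs catalyst (10 mol %), CH2Cl2, 40 °C
Reagents that add atoms: none
Why: Olefin cross-metathesis of the 1,1-disubstituted alkene with methyl acrylate gives the trisubstituted enoate with loss of ethene, the E isomer predominating (Z isomer removed by chromatography), and the neutral conditions leave the epimerisable C-9 centre alone.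

Step 11
Reactants: 20 methyl (2S,4R,5S,9S,10S)-2-hydroxy-9-[(3E)-5-methoxy-3-methyl-5-oxopent-3-en-1-yl]-4,10-dimethyl-8-oxo-cis-decalin-4-carboxylate
Product: 21 methyl (2S,4R,5S,9R,10R)-2-hydroxy-9-[(3E)-5-methoxy-3-methyl-5-oxopent-3-en-1-yl]-4,10-dimethyl-8-methylidene-cis-decalin-4-carboxylate
Conditions: Zn, CH2Br2, TiCl4 (excess), THF/CH2Cl2, 0 °C → rt
Reagents that add atoms: dibromomethane, BrCBr
Why: Takai–Lombardo methylenation converts the hindered, enolisable C-8 ketone into the exocyclic methylene without base, so C-9 is not epimerised and both esters survive.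

Step 12
Reactants: 21 methyl (2S,4R,5S,9R,10R)-2-hydroxy-9-[(3E)-5-methoxy-3-methyl-5-oxopent-3-en-1-yl]-4,10-dimethyl-8-methylidene-cis-decalin-4-carboxylate
Product: 22 (2S,4R,5S,9R,10R)-9-[(3E)-4-carboxy-3-methylbut-3-en-1-yl]-2-hydroxy-4,10-dimethyl-8-methylidene-cis-decalin-4-carboxylic acid (CNP0086784.8)
Conditions: LiI, 2,6-lutidine, 140 °C; then 1 M HCl
Reagents that add atoms: none
Why: SN2 demethylation of both methyl esters by iodide (the axial C-19 ester is too hindered for ordinary saponification) followed by acidification gives the diacid without touching a stereocentre or an alkene.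

## Compound list

1 | 2-methylcyclohex-2-en-1-one | CC1=CCCCC1=O | starting material
2 | (R)-2-methylcyclohex-2-en-1-ol | O[C@@H]1CCCC=C1C | intermediate
3 | trimethyl orthoacetate (1,1,1-trimethoxyethane) | CC(OC)(OC)OC | starting material
4 | methyl 2-[(1R)-2-methylcyclohex-2-en-1-yl]acetate | COC(=O)C[C@H]1CCCC=C1C | intermediate
5 | (R)-epichlorohydrin, (2R)-2-(chloromethyl)oxirane | ClC[C@H]1CO1 | starting material
6 | methyl (4R)-5-chloro-4-hydroxy-2-[(1R)-2-methylcyclohex-2-en-1-yl]pentanoate (C-2 epimers) | COC(=O)C(C[C@@H](O)CCl)[C@H]1CCCC=C1C | intermediate (not isolated)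
7 | methyl 2-[(1R)-2-methylcyclohex-2-en-1-yl]-3-[(2R)-oxiran-2-yl]propanoate (C-2 epimers) | COC(=O)C(C[C@@H]1CO1)[C@H]1CCCC=C1C | intermediate
8 | methyl 2-[(1R)-2-methyl-4-oxocyclohex-2-en-1-yl]-3-[(2R)-oxiran-2-yl]propanoate (C-2 epimers) | COC(=O)C(C[C@@H]1CO1)[C@H]1CCC(=O)C=C1C | intermediate
9 | methyl 2-[(1R)-3-iodo-2-methyl-4-oxocyclohex-2-en-1-yl]-3-[(2R)-oxiran-2-yl]propanoate (C-2 epimers) | COC(=O)C(C[C@@H]1CO1)[C@H]1CCC(=O)C(I)=C1C | intermediate
10 | isoprene (2-methylbuta-1,3-diene) | C=CC(C)=C | starting material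
11 | 9-(3-methylbut-3-en-1-yl)-9-borabicyclo[3.3.1]nonane | C=C(C)CCB1C2CCCC1CCC2 | intermediate (not isolated)
12 | methyl 2-[(1R)-2-methyl-3-(3-methylbut-3-en-1-yl)-4-oxocyclohex-2-en-1-yl]-3-[(2R)-oxiran-2-yl]propanoate (C-2 epimers) | COC(=O)C(C[C@@H]1CO1)[C@H]1CCC(=O)C(CCC(C)=C)=C1C | intermediate
13 | methyl (4R)-4-hydroxy-5-iodo-2-[(1R)-2-methyl-3-(3-methylbut-3-en-1-yl)-4-oxocyclohex-2-en-1-yl]pentanoate (C-2 epimers) | COC(=O)C(C[C@@H](O)CI)[C@H]1CCC(=O)C(CCC(C)=C)=C1C | intermediate (not isolated)
14 | methyl (4R)-5-iodo-2-[(1R)-2-methyl-3-(3-methylbut-3-en-1-yl)-4-oxocyclohex-2-en-1-yl]-4-(triethylsilyloxy)pentanoate (C-2 epimers) | COC(=O)C(C[C@@H](O[Si](CC)(CC)CC)CI)[C@H]1CCC(=O)C(CCC(C)=C)=C1C | intermediate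
15 | diiodosamarium enolate of the cyclised ketone: (2R,5R,10S) cis-decal-8-ene with 8-OSmI2, 9-(3-methylbut-3-en-1-yl), 10-CH3, 2-OSiEt3 and 4-CO2CH3 (C-4 epimers) | I[Sm](I)OC1CC[C@H]2[C@](C)(C[C@H](O[Si](CC)(CC)CC)CC2C(=O)OC)C=1CCC(C)=C | intermediate (not isolated)
16 | methyl (2R,5R,10S)-10-methyl-9-(3-methylbut-3-en-1-yl)-2-(triethylsilyloxy)-8-(trimethylsilyloxy)-cis-decal-8-ene-4-carboxylate (C-4 epimers) | C[Si](C)(C)OC1CC[C@H]2[C@](C)(C[C@H](O[Si](CC)(CC)CC)CC2C(=O)OC)C=1CCC(C)=C | intermediate
17 | methyl (2S,4R,5S,10S)-4,10-dimethyl-9-(3-methylbut-3-en-1-yl)-2-(triethylsilyloxy)-8-(trimethylsilyloxy)-cis-decal-8-ene-4-carboxylate | C[Si](C)(C)OC1CC[C@H]2[C@](C)(C[C@H](O[Si](CC)(CC)CC)C[C@@]2(C)C(=O)OC)C=1CCC(C)=C | intermediate (not isolated)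
18 | methyl (2S,4R,5S,9S,10S)-2-hydroxy-4,10-dimethyl-9-(3-methylbut-3-en-1-yl)-8-oxo-cis-decalin-4-carboxylate | O=C1CC[C@H]2[C@](C)(C[C@H](O)C[C@@]2(C)C(=O)OC)[C@@H]1CCC(C)=C | intermediate
19 | methyl acrylate | C=CC(=O)OC | starting material
20 | methyl (2S,4R,5S,9S,10S)-2-hydroxy-9-[(3E)-5-methoxy-3-methyl-5-oxopent-3-en-1-yl]-4,10-dimethyl-8-oxo-cis-decalin-4-carboxylate | O=C1CC[C@H]2[C@](C)(C[C@H](O)C[C@@]2(C)C(=O)OC)[C@@H]1CC/C(C)=C/C(=O)OC | intermediate
21 | methyl (2S,4R,5S,9R,10R)-2-hydroxy-9-[(3E)-5-methoxy-3-methyl-5-oxopent-3-en-1-yl]-4,10-dimethyl-8-methylidene-cis-decalin-4-carboxylate | C=C1CC[C@H]2[C@](C)(C[C@H](O)C[C@@]2(C)C(=O)OC)[C@@H]1CC/C(C)=C/C(=O)OC | intermediate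
22 | (2S,4R,5S,9R,10R)-9-[(3E)-4-carboxy-3-methylbut-3-en-1-yl]-2-hydroxy-4,10-dimethyl-8-methylidene-cis-decalin-4-carboxylic acid (CNP0086784.8) | C=C1CC[C@H]2[C@](C)(C[C@H](O)C[C@@]2(C)C(=O)O)[C@@H]1CC/C(C)=C/C(=O)O | target

## Step count and risk

Total step count: 12. Longest linear sequence: 12 steps (1 → 22); compounds 3, 5, 10 and 19 enter in single steps.

Steps most likely to fail:

Step 3 (ester enolate plus epoxide). Openings of epoxides by ester enolates are sluggish, and chloride transfer from Et2AlCl or Claisen self-condensation can compete. The fallback sets out from 4: saponification (LiOH, aqueous THF) gives 2-[(1R)-2-methylcyclohex-2-en-1-yl]acetic acid F1, whose carboxylate dianion (2 equiv LiN(iPr)2, THF) opens (R)-epichlorohydrin 5 at the ring CH2. Acidic work-up lactonises the hydroxy acid to (5R)-5-(chloromethyl)-3-[(1R)-2-methylcyclohex-2-en-1-yl]oxolan-2-one F2. K2CO3 in MeOH (lactone methanolysis, then epoxide closure) returns the material to the route at 7.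

Step 8 (key radical cyclisation with enolate capture). The primary radical may be reduced to an alkylsamarium that eliminates the β-silyloxy group before it cyclises onto the hindered tetrasubstituted enone, or the samarium enolate may be lost before silylation. The fallback sets out from 14: a tin-hydride chain reaction (Bu3SnH by syringe pump, AIBN, benzene, 80 °C) closes ring A by the same 6-exo radical addition and gives the saturated ketone methyl (2R,5R,10S)-10-methyl-9-(3-methylbut-3-en-1-yl)-8-oxo-2-(triethylsilyloxy)-cis-decalin-4-carboxylate F3. Thermodynamic enol silylation (Me3SiI, HN(SiMe3)2, CH2Cl2, −20 °C → rt), which goes to the more substituted and strain-relieving C-8/C-9 side, then returns the material to the route at 16.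

Step 10 (cross-metathesis of a 1,1-disubstituted alkene). Conversion can be low and the E/Z ratio modest. The fallback sets out from 18: ozonolysis of its only alkene (O3, CH2Cl2/MeOH, −78 °C; Me2S) gives the methyl ketone methyl (2S,4R,5S,9S,10S)-2-hydroxy-4,10-dimethyl-8-oxo-9-(3-oxobutyl)-cis-decalin-4-carboxylate F4. A Horner–Wadsworth–Emmons olefination under mild conditions (trimethyl phosphonoacetate made from methyl bromoacetate and P(OMe)3, LiCl, DBU, MeCN), which takes the unhindered methyl ketone in preference to the C-8 ketone, returns the material to the route at 20.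

Further compounds

F1 | step 3 | 2-[(1R)-2-methylcyclohex-2-en-1-yl]acetic acid | OC(=O)C[C@H]1CCCC=C1C
F2 | step 3 | (5R)-5-(chloromethyl)-3-[(1R)-2-methylcyclohex-2-en-1-yl]oxolan-2-one (C-3 epimers) | O=C1O[C@@H](CCl)CC1[C@H]1CCCC=C1C
F3 | step 8 | methyl (2R,5R,10S)-10-methyl-9-(3-methylbut-3-en-1-yl)-8-oxo-2-(triethylsilyloxy)-cis-decalin-4-carboxylate (C-4 and C-9 epimers) | O=C1CC[C@H]2[C@](C)(C[C@H](O[Si](CC)(CC)CC)CC2C(=O)OC)C1CCC(C)=C
F4 | step 10 | methyl (2S,4R,5S,9S,10S)-2-hydroxy-4,10-dimethyl-8-oxo-9-(3-oxobutyl)-cis-decalin-4-carboxylate | O=C1CC[C@H]2[C@](C)(C[C@H](O)C[C@@]2(C)C(=O)OC)[C@@H]1CCC(C)=O
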